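**Strategy.** The target's benzene ring carries oxygen on alternate carbons (C3–OH, C5–OMe) and, at C1, a chain oxygenated at its second carbon. Opening the ring bond between aryl C1 and the CH that lies between C1 and the phenolic carbon unfolds all of this into a linear 3,5,7-triketo ester. In one operation (carbonate, then acid) the C2 enolate closes onto the C7 ketone and the new carbocycle aromatizes to a 2,4-dihydroxybenzoate, whose ester later differentiates the two phenols and is then excised. The precursor is methyl (9R)-3,5,7-trioxo-9-(triisopropylsilyloxy)icosanoate; C9 comes from (R)-3-hydroxytetradecanoic acid, and a TIPS ether is preferred to TBS so that the acid stage cannot free the C9 hydroxyl.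

Key step: step 6

Remark on the chemistry: the carbinol centre is (R) in every compound (priorities O > ring-side CH2 > undecyl CH2 throughout) and no step breaks a bond to it. Acetyl chloride 6 serves both as the C5–C6 unit of the chain and as the final acylating agent. Triketo ester 12 is drawn in its all-keto form although it should exist as a keto–enol mixture.

**Step 1**
Reactants: 1 (3R)-3-hydroxytetradecanoic acid
Product: 3 (3R)-3-(triisopropylsilyloxy)tetradecanoic acid, via triisopropylsilyl ester 2 (not isolated)
Conditions: TIPSOTf (2.4 equiv), 2,6-lutidine, CH2Cl2, 0 °C → rt; then K2CO3, MeOH/THF/H2O, rt; 1 M HCl to pH 3, 0 °C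
Reagents that add atoms: triisopropylsilyl trifluoromethanesulfonate, CC(C)[Si](OS(=O)(=O)C(F)(F)F)(C(C)C)C(C)C
Why: O-Silylation with a silyl triflate and a hindered pyridine base caps both the secondary hydroxyl and the carboxyl, and mild carbonate hydrolysis then cleaves only the far more labile silyl ester, leaving the untouched (R) centre as its TIPS ether.

**Step 2**
Reactants: 3 (3R)-3-(triisopropylsilyloxy)tetradecanoic acid
Product: 4 1-[(3R)-3-(triisopropylsilyloxy)tetradecanoyl]-1H-imidazole
Conditions: 1,1'-carbonyldiimidazole (1.2 equiv), CH2Cl2, rt; quick cold-water wash, dry, used crude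
Reagents that add atoms: 1,1'-carbonyldiimidazole, O=C(n1ccnc1)n1ccnc1
Why: Carboxyl activation by CDI (acyl transfer with loss of CO2 and imidazole) gives the N-acyl imidazole under neutral conditions that can neither epimerize nor eliminate at the β-silyloxy centre.

**Step 3**
Reactants: 5 2,2,6-trimethyl-4H-1,3-dioxin-4-one; 6 acetyl chloride
Product: 8 2,2-dimethyl-6-(2-oxopropyl)-4H-1,3-dioxin-4-one, via lithium dienolate 7 (not isolated)
Conditions: 5 (2.0 equiv), LiN(SiMe3)2 (2.0 equiv), THF, −78 °C; then 6 (1.0 equiv), −78 °C; 1 M HCl quench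
Reagents that add atoms: none
Why: LiN(SiMe3)2 removes a proton from the C6 methyl group to give the extended dienolate, which is C-acylated at that carbon by acetyl chloride (vinylogous Claisen-type acylation), the second equivalent of dienolate taking up the proton of the more acidic β-keto product.

**Step 4**
Reactants: 8 2,2-dimethyl-6-(2-oxopropyl)-4H-1,3-dioxin-4-one; 4 1-[(3R)-3-(triisopropylsilyloxy)tetradecanoyl]-1H-imidazole
Product: 10 6-[(6R)-2,4-dioxo-6-(triisopropylsilyloxy)heptadecyl]-2,2-dimethyl-4H-1,3-dioxin-4-one, via dilithium dianion 9 (not isolated)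
Conditions: 8 (2.2 equiv), LiN(iPr)2 (4.4 equiv), THF, −78 °C; then 4 (1.0 equiv) in THF, −78 → −40 °C; cold 1 M HCl to pH 3–4
Reagents that add atoms: none
Why: Double deprotonation gives a 1,3-dicarbonyl-type dianion that reacts at its last-formed terminal carbanion, so Claisen-type C-acylation by the acyl imidazole extends the chain at the former methyl carbon, while excess dianion absorbs the acidic product and the low temperature suppresses β-elimination of the silyloxy group.

**Step 5**
Reactants: 10 6-[(6R)-2,4-dioxo-6-(triisopropylsilyloxy)heptadecyl]-2,2-dimethyl-4H-1,3-dioxin-4-one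
Product: 12 methyl (9R)-3,5,7-trioxo-9-(triisopropylsilyloxy)icosanoate, via acylketene 11 (not isolated)
Conditions: MeOH (20 equiv), toluene, 110 °C (sealed tube); concentrate, use crude
Reagents that add atoms: methanol, CO
Why: Thermal retro-hetero-Diels–Alder fragmentation of the 2,2-dimethyl-1,3-dioxin-4-one expels acetone and the resulting acylketene is trapped by the large excess of methanol as the β-keto methyl ester before its own enol oxygen can close a pyranone.

**Step 6**
Reactants: 12 methyl (9R)-3,5,7-trioxo-9-(triisopropylsilyloxy)icosanoate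
Product: 14 methyl 2,4-dihydroxy-6-[(2R)-2-(triisopropylsilyloxy)tridecyl]benzoate, via cyclic aldol adduct 13 (not isolated)
Conditions: Cs2CO3 (3 equiv), MeOH, rt; then HCl in MeOH to pH 2–3, 0 °C → rt
Reagents that add atoms: none
Why: Carbonate converts the triketo ester into a polyenolate whose C2 carbon, flanked by the ester and the C3 ketone, adds to the C7 carbonyl and forms the C2–C7 bond; acidification then dehydrates adduct 13 and the two remaining ring ketones enolize, which makes the benzene ring irreversibly. The closest known reaction type is the base-mediated intramolecular aldol aromatization of 3,5,7-triketo esters to 2,4-dihydroxybenzoates, the laboratory counterpart of alkylresorcinol-type polyketide folding. The six-membered carbocycle (C2 to C7) closes in a 6-exo-trig mode at the C7 carbonyl, which is 6-(enolendo)-exo-trig if the nucleophile is counted as the C3-ketone enolate and 6-(enolexo)-exo-trig if counted as the ester enolate, both being allowed closures. No stereocentre is created in the product (the two of adduct 13 vanish on aromatization) and C9, insulated by the C8 methylene, is not touched. The step needs aldol closure to win over Claisen closure of C6 onto the ester carbon C1, over O-cyclization to pyranones and over β-elimination of the C9 silyloxy group: the mild carbonate/methanol medium and the poorly electrophilic methyl ester favour the aldol mode, the base stage is completed before any acid is added, and the enolate character of C7 in the polyanion disfavours deprotonation at C8. The TIPS ether should withstand the brief methanolic acid, so the C9 oxygen cannot be freed to lactonize onto the ortho ester.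

**Step 7**
Reactants: 14 methyl 2,4-dihydroxy-6-[(2R)-2-(triisopropylsilyloxy)tridecyl]benzoate
Product: 15 methyl 2-hydroxy-4-methoxy-6-[(2R)-2-(triisopropylsilyloxy)tridecyl]benzoate
Conditions: MeI (1.2 equiv), K2CO3 (1.5 equiv), acetone, rt → 40 °C
Reagents that add atoms: iodomethane, CI
Why: Williamson O-methylation with about one equivalent of MeI and a weak base should take place only at the para hydroxyl, because the ortho hydroxyl is tied up in a hydrogen bond to the ester carbonyl and is far less acidic and nucleophilic.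

**Step 8**
Reactants: 15 methyl 2-hydroxy-4-methoxy-6-[(2R)-2-(triisopropylsilyloxy)tridecyl]benzoate
Product: 17 3-methoxy-5-[(2R)-2-(triisopropylsilyloxy)tridecyl]phenol, via salicylic acid 16 (not isolated)
Conditions: KOH, DMSO/H2O, 90 °C (Ar); 1 M HCl to pH 3, 0 °C, extract; then toluene, 110 °C
Reagents that add atoms: none
Why: Hot hydroxide saponifies the hindered salicylate ester and the free 2-hydroxy-4-methoxybenzoic acid, whose ipso carbon is activated by an ortho and a para oxygen donor, undergoes thermal protodecarboxylation, while the base-stable TIPS ether keeps the chain oxygen from lactonizing onto the carboxyl.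

**Step 9**
Reactants: 17 3-methoxy-5-[(2R)-2-(triisopropylsilyloxy)tridecyl]phenol
Product: 18 3-[(2R)-2-hydroxytridecyl]-5-methoxyphenol
Conditions: Bu4NF (3 equiv), THF, rt → 45 °C; AcOH quench
Reagents that add atoms: none
Why: Fluoride-mediated desilylation breaks the Si–O bond only, so the carbinol carbon keeps its (R) configuration.

**Step 10**
Reactants: 18 3-[(2R)-2-hydroxytridecyl]-5-methoxyphenol; 6 acetyl chloride
Product: 19 (2R)-1-(3-acetoxy-5-methoxyphenyl)tridecan-2-yl acetate
Conditions: 6 (3 equiv), pyridine, DMAP (cat.), CH2Cl2, 0 °C → rt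
Reagents that add atoms: none
Why: Pyridine/DMAP-mediated O-acylation with acetyl chloride esterifies the phenol and the secondary alcohol alike without breaking a bond at the stereocentre.

**Step 11**
Reactants: 19 (2R)-1-(3-acetoxy-5-methoxyphenyl)tridecan-2-yl acetate
Product: 20 (2R)-1-(3-hydroxy-5-methoxyphenyl)tridecan-2-yl acetate
Conditions: pyrrolidine (1.5 equiv), THF, 0 °C → rt
Reagents that add atoms: none
Why: Chemoselective aminolysis: the aryl acetate, with its phenoxide leaving group, is attacked by the secondary amine far faster than the unactivated secondary alkyl acetate, so only the phenolic acetyl group is removed.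

**Compound list**
1 | (3R)-3-hydroxytetradecanoic acid | CCCCCCCCCCC[C@H](CC(=O)O)O | starting material
2 | triisopropylsilyl (3R)-3-(triisopropylsilyloxy)tetradecanoate (formed in the flask) | CCCCCCCCCCC[C@H](CC(=O)O[Si](C(C)C)(C(C)C)C(C)C)O[Si](C(C)C)(C(C)C)C(C)C | intermediate
3 | (3R)-3-(triisopropylsilyloxy)tetradecanoic acid | CCCCCCCCCCC[C@H](CC(=O)O)O[Si](C(C)C)(C(C)C)C(C)C | intermediate
4 | 1-[(3R)-3-(triisopropylsilyloxy)tetradecanoyl]-1H-imidazole | CCCCCCCCCCC[C@H](CC(=O)n1ccnc1)O[Si](C(C)C)(C(C)C)C(C)C | intermediate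
5 | 2,2,6-trimethyl-4H-1,3-dioxin-4-one | CC1=CC(=O)OC(C)(C)O1 | starting material
6 | acetyl chloride | CC(Cl)=O | starting material
7 | lithium 2,2-dimethyl-6-methylidene-6H-1,3-dioxin-4-olate (formed in the flask) | [Li+].C=C1C=C([O-])OC(C)(C)O1 | intermediate
8 | 2,2-dimethyl-6-(2-oxopropyl)-4H-1,3-dioxin-4-one | CC(=O)CC1=CC(=O)OC(C)(C)O1 | intermediate
9 | dilithium 2,2-dimethyl-6-(2-oxidoprop-2-en-1-ylidene)-6H-1,3-dioxin-4-olate (formed in the flask) | [Li+].[Li+].C=C([O-])C=C1C=C([O-])OC(C)(C)O1 | intermediate
10 | 6-[(6R)-2,4-dioxo-6-(triisopropylsilyloxy)heptadecyl]-2,2-dimethyl-4H-1,3-dioxin-4-one | CCCCCCCCCCC[C@H](CC(=O)CC(=O)CC1=CC(=O)OC(C)(C)O1)O[Si](C(C)C)(C(C)C)C(C)C | intermediate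
11 | (9R)-9-(triisopropylsilyloxy)icos-1-ene-1,3,5,7-tetrone, the acylketene (formed in the flask) | CCCCCCCCCCC[C@H](CC(=O)CC(=O)CC(=O)C=C=O)O[Si](C(C)C)(C(C)C)C(C)C | intermediate
12 | methyl (9R)-3,5,7-trioxo-9-(triisopropylsilyloxy)icosanoate | CCCCCCCCCCC[C@H](CC(=O)CC(=O)CC(=O)CC(=O)OC)O[Si](C(C)C)(C(C)C)C(C)C | intermediate
13 | methyl 2-hydroxy-4,6-dioxo-2-[(2R)-2-(triisopropylsilyloxy)tridecyl]cyclohexane-1-carboxylate (formed in the flask, ring stereocentres undefined) | CCCCCCCCCCC[C@H](CC1(O)CC(=O)CC(=O)C1C(=O)OC)O[Si](C(C)C)(C(C)C)C(C)C | intermediate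
14 | methyl 2,4-dihydroxy-6-[(2R)-2-(triisopropylsilyloxy)tridecyl]benzoate | CCCCCCCCCCC[C@H](Cc1cc(O)cc(O)c1C(=O)OC)O[Si](C(C)C)(C(C)C)C(C)C | intermediate
15 | methyl 2-hydroxy-4-methoxy-6-[(2R)-2-(triisopropylsilyloxy)tridecyl]benzoate | CCCCCCCCCCC[C@H](Cc1cc(OC)cc(O)c1C(=O)OC)O[Si](C(C)C)(C(C)C)C(C)C | intermediate
16 | 2-hydroxy-4-methoxy-6-[(2R)-2-(triisopropylsilyloxy)tridecyl]benzoic acid (formed in the flask) | CCCCCCCCCCC[C@H](Cc1cc(OC)cc(O)c1C(=O)O)O[Si](C(C)C)(C(C)C)C(C)C | intermediate
17 | 3-methoxy-5-[(2R)-2-(triisopropylsilyloxy)tridecyl]phenol | CCCCCCCCCCC[C@H](Cc1cc(O)cc(OC)c1)O[Si](C(C)C)(C(C)C)C(C)C | intermediate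
18 | 3-[(2R)-2-hydroxytridecyl]-5-methoxyphenol | CCCCCCCCCCC[C@H](Cc1cc(O)cc(OC)c1)O | intermediate
19 | (2R)-1-(3-acetoxy-5-methoxyphenyl)tridecan-2-yl acetate | CCCCCCCCCCC[C@H](Cc1cc(OC(C)=O)cc(OC)c1)OC(C)=O | intermediate
20 | (2R)-1-(3-hydroxy-5-methoxyphenyl)tridecan-2-yl acetate (CNP0215596.1) | CCCCCCCCCCC[C@H](Cc1cc(O)cc(OC)c1)OC(C)=O | target

**Step count.** Total: 11 steps. Longest linear sequence: 10 steps (steps 1, 2, 4, 5, 6, 7, 8, 9, 10, 11); step 3 is the side branch.

**Steps most likely to fail**

1. Step 6. The closure may stray into the Claisen mode (C6 onto C1) or into O-cyclization to pyranones, the C9 silyloxy group may be lost by β-elimination, or acid may strip the silyl group so that the freed hydroxyl lactonizes onto the ester. The ring can instead be closed before the ester is unmasked. Setting out from 10, triethylamine in CH2Cl2 at room temperature should aromatize the diketo-dioxinone with the dioxinone ring still in place (same C–C bond, no free ester, no acid) to 7-hydroxy-2,2-dimethyl-5-[(2R)-2-(triisopropylsilyloxy)tridecyl]-4H-1,3-benzodioxin-4-one F1. MeI and K2CO3 in acetone would methylate its only free phenol to 7-methoxy-2,2-dimethyl-5-[(2R)-2-(triisopropylsilyloxy)tridecyl]-4H-1,3-benzodioxin-4-one F2. Aqueous KOH should then open the acylal-type ring with loss of acetone and come back to the route at salicylic acid 16, which is decarboxylated to 17 as in step 8.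

2. Step 4. Proton transfer from the acidic product to unreacted dianion, O-acylation, or enolization of the acyl imidazole with expulsion of silanolate may hold the C-acylation back. The same carbon–carbon bond can be made by aldol addition and the oxidation level corrected afterwards. Setting out from 3, BH3·THF should reduce the acid to (3R)-3-(triisopropylsilyloxy)tetradecan-1-ol F3, and Dess–Martin periodinane should oxidize this to (3R)-3-(triisopropylsilyloxy)tetradecanal F4. Addition of this aldehyde to dianion 9 at −78 °C should give 6-[(6R)-4-hydroxy-2-oxo-6-(triisopropylsilyloxy)heptadecyl]-2,2-dimethyl-4H-1,3-dioxin-4-one F5 as a mixture of carbinol epimers, which does not matter. A second Dess–Martin oxidation of the β-hydroxy ketone comes back to the route at 10.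

3. Step 8. Hydrolysis of the hindered, hydrogen-bonded ester may stall, or the silyl ether may be lost in hot base so that the chain hydroxyl lactonizes on acidification instead of the acid decarboxylating. The ester can be chosen so that hydrogenolysis removes it. Setting out from 10, thermolysis in toluene at 110 °C with benzyl alcohol in place of methanol should give benzyl (9R)-3,5,7-trioxo-9-(triisopropylsilyloxy)icosanoate F6. Cs2CO3 in THF followed by HCl in dioxane should aromatize it to benzyl 2,4-dihydroxy-6-[(2R)-2-(triisopropylsilyloxy)tridecyl]benzoate F7, and MeI with K2CO3 should give benzyl 2-hydroxy-4-methoxy-6-[(2R)-2-(triisopropylsilyloxy)tridecyl]benzoate F8. H2 over Pd/C in EtOAc should then cleave the benzyl ester under neutral conditions and come back to the route at 16, which is warmed in toluene to give 17.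

**Further compounds**
F1 | step 6 | 7-hydroxy-2,2-dimethyl-5-[(2R)-2-(triisopropylsilyloxy)tridecyl]-4H-1,3-benzodioxin-4-one | CCCCCCCCCCC[C@H](Cc1cc(O)cc2OC(C)(C)OC(=O)c12)O[Si](C(C)C)(C(C)C)C(C)C
F2 | step 6 | 7-methoxy-2,2-dimethyl-5-[(2R)-2-(triisopropylsilyloxy)tridecyl]-4H-1,3-benzodioxin-4-one | CCCCCCCCCCC[C@H](Cc1cc(OC)cc2OC(C)(C)OC(=O)c12)O[Si](C(C)C)(C(C)C)C(C)C
F3 | step 4 | (3R)-3-(triisopropylsilyloxy)tetradecan-1-ol | CCCCCCCCCCC[C@H](CCO)O[Si](C(C)C)(C(C)C)C(C)C
F4 | step 4 | (3R)-3-(triisopropylsilyloxy)tetradecanal | CCCCCCCCCCC[C@H](CC=O)O[Si](C(C)C)(C(C)C)C(C)C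
F5 | step 4 | 6-[(6R)-4-hydroxy-2-oxo-6-(triisopropylsilyloxy)heptadecyl]-2,2-dimethyl-4H-1,3-dioxin-4-one | CCCCCCCCCCC[C@H](CC(O)CC(=O)CC1=CC(=O)OC(C)(C)O1)O[Si](C(C)C)(C(C)C)C(C)C
F6 | step 8 | benzyl (9R)-3,5,7-trioxo-9-(triisopropylsilyloxy)icosanoate | CCCCCCCCCCC[C@H](CC(=O)CC(=O)CC(=O)CC(=O)OCc1ccccc1)O[Si](C(C)C)(C(C)C)C(C)C
F7 | step 8 | benzyl 2,4-dihydroxy-6-[(2R)-2-(triisopropylsilyloxy)tridecyl]benzoate | CCCCCCCCCCC[C@H](Cc1cc(O)cc(O)c1C(=O)OCc1ccccc1)O[Si](C(C)C)(C(C)C)C(C)C
F8 | step 8 | benzyl 2-hydroxy-4-methoxy-6-[(2R)-2-(triisopropylsilyloxy)tridecyl]benzoate | CCCCCCCCCCC[C@H](Cc1cc(OC)cc(O)c1C(=O)OCc1ccccc1)O[Si](C(C)C)(C(C)C)C(C)C
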